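## Structural features

The target 15 is a flavanone. Benzene ring A is fused through C4a and C8a to the 2,3-dihydropyran-4-one ring C, and the catechol ring B is attached to C2 by a single C–C bond. Ring A carries four different groups in fixed order: OH at C5 (hydrogen-bonded to the C4 carbonyl), H at C6, OMe at C7 and the 3-methylbut-2-enyl (prenyl) chain at C8, next to the ring oxygen O1 on C8a. C2 is the only stereocentre (S; CIP order O1 > ring B > C3 > H). It has no stereogenic neighbour, so its configuration cannot be relayed and must come from a catalyst or an earlier chiral building block. Three groups are fragile. The C2 configuration is lost by reversible opening of ring C across O1–C2 (retro-oxa-Michael to the 2'-hydroxychalcone, favoured by base and by a free 4'-phenoxide). The trisubstituted prenyl alkene rules out hydrogenolysis and strong protic or Lewis acid. The catechol is easily oxidised. The real difficulty is twofold: C2 must be set with absolute control in a step after which nothing strongly basic or acidic is needed, and the prenyl group must go to C8 and not to C6. The key step uses the C2–H bond. It is α to O1 and benzylic to the electron-rich ring B, and it lies six atoms from C3 along C3–C4–C4a–C8a–O1–C2. The fifth atom of that chain, O1, has no hydrogen, so a carbene at C3 has one activated C–H bond within reach and can form ring C and the stereocentre by inserting into it.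

## Logic of the disconnections

15 ⇒ 14. The three aryl O–Si bonds (at O5, O3' and O4') are cut. Free phenols cannot be carried through a carbene step, least of all O5–H, which would close a five-membered ring by O–H insertion. Using silyl groups on all three oxygens allows one buffered fluoride operation at the end. That avoids the acid needed for acetal protecting groups (a risk to the prenyl alkene) and the hydrogenolysis needed for benzyl ethers. The demand on the forward step is that no phenoxide persists, because a 4'-phenoxide opens ring C and erases C2.

14 ⇒ 13. The C2–C3 bond is cut. This removes ring C and the only stereocentre in one move and leaves an achiral, open precursor. The forward step must select one of two enantiotopic benzylic hydrogens and must prefer C–H insertion to attack on the O1 lone pair. C3 stays unsubstituted, so no second stereocentre arises. The group on O5 must have no α-C–H bond and must make O5 a poor nucleophile. A triisopropylsilyl group is chosen over a smaller silyl group for this reason, and for its resistance to base and to silyl transfer in the step that makes 13. Ring B carries tert-butyldimethylsilyl groups and not acetal ethers, whose hydridic O–CH2–O bonds and Lewis-basic oxygens are needless liabilities beside a carbene and whose removal needs acid.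

13 ⇒ 11 (through 12). The C3=N2 unit is cut, which leads back to a methyl ketone. C3 is then the acetyl carbon of the commercial ring A building block, and no homologation of a benzoic acid with diazomethane is needed. The forward step must activate the methyl group by transient trifluoroacetylation (12) and must not move the silyl group from O5 to the enolate oxygen.

11 ⇒ 10 + 3. The O1–CH2 bond is cut, which joins ring A and ring B convergently. The forward step must etherify a hindered, hydrogen-bonded phenol without carbonate or hydroxide, which endanger aryl silyl ethers. A Mitsunobu coupling with the alcohol 3 itself does this and saves the separate preparation of a labile benzyl bromide.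

10 ⇒ 8 (through 9). The C8–CH2 bond of the prenyl group is cut. Direct C-prenylation of such a ring is unselective between C6, C8 and oxygen. A [3,3] shift from the oxygen that becomes O1 delivers the chain to the neighbouring carbon only, since the other ortho position carries the acetyl group. The allyl inversion requires a 1,1-dimethylallyl ether in 8.

8 ⇒ 7 + 5. The tertiary C–O bond of the allyl ether is cut. A tertiary ether cannot be made by direct displacement, so the forward step is a palladium π-allyl substitution, which must go to the more substituted allyl terminus.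

7 ⇒ 6. The O5–Si bond is cut. The two hydroxyls of 6 are equivalent, so whichever is silylated gives the same product. The silyl group marks the future O5 and the free hydroxyl becomes O1. The forward step must stop after one silylation.

5 ⇒ 4 and 3 ⇒ 2 ⇒ 1. The carbonate C–O bond of 5 is cut back to the tertiary alcohol 4. The alcohol 3 comes from 1 by silylation of both phenols (2) and reduction of the aldehyde. These are routine functional-group steps.

## Other disconnections considered

Alternative 1: Three bonds of ring A are cut at once (C4a–C8a, C5–C6 and C7–C8). This leads back to the tethered diyne A1, (5S)-5-[3,4-bis(methoxymethoxy)phenyl]-1-ethoxy-5-(5-methylhex-4-en-1-ynyloxy)pent-1-yn-3-one, and methoxyacetylene A2.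
- Forward step: [Rh(cod)2]BF4 with BINAP, a cationic complex of monovalent rhodium, would couple the two alkynes of A1 oxidatively to a rhodacyclopentadiene, which closes ring C. Head-to-tail insertion of A2 would then complete ring A and give the 5-O-ethyl flavanone A3. Chelation-assisted cleavage of the ethyl ether and acetal removal would lead to 15.
- In its favour: every ring A substituent is fixed by an alkyne terminus, so no Claisen step and no differentiation of phenols is needed. On regiocontrol of ring A and on bonds formed per step this plan is better than the chosen one. C2 is already present in A1, so the key step need not be enantioselective.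
- Against it: A1 holds the C2 oxygen β to a ketone as an ynolate leaving group, so β-elimination across C2–C3 would erase the stereocentre. The ynol ether of a secondary benzylic alcohol is also thermally labile and hard to make in enantioenriched form. A2 is volatile and prone to self-trimerisation, and its orientation of insertion between two polarised alkynes is not assured. The 5-O-ethyl group needs a Lewis-acid dealkylation beside a prenyl group.
- Comparison: the carbene route sets C2 under catalyst control, which is less certain in principle. Its precursor 13 is robust and is reached in few steps from an intact aromatic ring. The assembly of A1 (an asymmetric aldol-type step, O-alkynylation, alkyne alkylation) would take more steps than the whole route to 13.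

Alternative 2: The O1–C8a bond is cut. This leads back to the aryl triflate A4, 2-[(3S)-3-[3,4-bis(methoxymethoxy)phenyl]-1-(tert-butyldimethylsilyloxy)-3-hydroxypropyl]-5-methoxy-3-(methoxymethoxy)-6-(3-methylbut-2-enyl)phenyl trifluoromethanesulfonate.
- Forward step: Pd(OAc)2 (reduced in the flask to zerovalent palladium), a bulky dialkylbiarylphosphine and K3PO4 would bring about oxidative addition into the C8a–O triflate bond, exchange of triflate for the secondary alkoxide, and C–O reductive elimination to the chroman A5. Desilylation at C4, oxidation to the ketone and acetal removal would then give 15.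
- In its favour: the stereocentre is made earlier by dependable carbonyl chemistry, and the coupling breaks no bond at C2. On certainty of configuration this plan is better than the chosen one. It also needs no diazo compound and has no ylide pathway, which is a safety and chemoselectivity advantage.
- Against it: C8a is flanked by the prenyl group and by the branched side chain and sits on an electron-rich ring, so both oxidative addition and C–O reductive elimination are hindered. β-Hydride elimination from the palladium alkoxide and base-induced S–O cleavage of the triflate compete. C4 must be carried at the alcohol level, which adds a second, inconsequential stereocentre and two redox adjustments. The three ring A oxygens must be differentiated so that the triflate sits on the right one.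
- Comparison: in mechanism it is a two-electron cross-coupling against a carbene insertion. In step count it is clearly longer, both before the key step and after it (three operations against one).

Alternative 3: The C3–C4 bond is cut (with the C2–H bond). This leads back to the aldehyde A6, 2-[1-[3,4-bis(methoxymethoxy)phenyl]ethenyloxy]-6-hydroxy-4-methoxy-3-(3-methylbut-2-enyl)benzaldehyde.
- Forward step: [Rh(cod)2]BF4 and a chiral bisphosphine would insert rhodium into the aldehyde C–H bond, assisted by the neighbouring O5 hydroxyl, to give an acyl hydride of trivalent rhodium. Hydride delivery to C2 of the enol ether and C3–C4 reductive elimination would close ring C to the flavanone A7. Acetal removal alone would then give 15.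
- In its favour: the step is a pure isomerisation with no leaving group. The free 5-OH is used as an anchor and not protected, so on atom economy and on protecting-group count this plan is better. Like the chosen plan it sets C2 from an achiral precursor under catalyst control, and on that point the two are equal.
- Against it: A6 is an aryl 1-arylvinyl ether, which is awkward to make next to an aldehyde and a free phenol and hydrolyses readily under acid. Closing a six-membered ketone by hydroacylation is less favourable than five-membered closure, so the exo mode and decarbonylation compete. The two substituents on the alkene carbon (aryl and aryloxy) are similar in size, so face selection is uncertain. The ring A building block would have to carry a formyl group in place of acetyl.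
- Comparison: the post-key-step sequence is as short as in the chosen plan, but the precursor is more fragile than 13 and its preparation is longer and less secure.

Key step: step 9

The sense of induction in this step is not assigned in advance: the catalyst, Rh2(PTTL)4, is used as whichever enantiomer delivers the 2S product.

## Route

Step 1
Reactants: 1 3,4-dihydroxybenzaldehyde
Product: 2 3,4-bis(tert-butyldimethylsilyloxy)benzaldehyde
Conditions: TBSCl (2.3 equiv), imidazole, DMF, rt
Reagents that add atoms: tert-butyldimethylsilyl chloride, CC(C)(C)[Si](C)(C)Cl
Why: Imidazole-mediated O-silylation of both phenols; the aldehyde is inert under these conditions.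

Step 2
Reactants: 2 3,4-bis(tert-butyldimethylsilyloxy)benzaldehyde
Product: 3 [3,4-bis(tert-butyldimethylsilyloxy)phenyl]methanol
Conditions: NaBH4, THF/MeOH, 0 °C
Reagents that add atoms: none
Why: Chemoselective hydride reduction of the aldehyde; the aryl silyl ethers of the electron-rich ring should tolerate borohydride at 0 °C for the short reaction time.

Step 3
Reactants: 4 2-methylbut-3-en-2-ol
Product: 5 tert-butyl 2-methylbut-3-en-2-yl carbonate
Conditions: n-BuLi, THF, –78 → 0 °C; Boc2O, 0 °C → rt
Reagents that add atoms: di-tert-butyl dicarbonate, CC(C)(C)OC(=O)OC(=O)OC(C)(C)C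
Why: O-acylation of the lithium alkoxide of the tertiary allylic alcohol gives the mixed carbonate, the ionisable partner for step 5.

Step 4
Reactants: 6 2',6'-dihydroxy-4'-methoxyacetophenone
Product: 7 1-[2-hydroxy-4-methoxy-6-(triisopropylsilyloxy)phenyl]ethanone
Conditions: TIPSCl (1.05 equiv), imidazole, DMF, 0 °C → rt
Reagents that add atoms: triisopropylsilyl chloride, CC(C)[Si](Cl)(C(C)C)C(C)C
Why: The two hydroxyls are equivalent, and after one silylation the remaining one is locked in a six-membered hydrogen bond to the acetyl carbonyl and reacts much more slowly with the bulky chlorosilane, so the reaction should stop at the monosilyl ether.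

Step 5
Reactants: 7 1-[2-hydroxy-4-methoxy-6-(triisopropylsilyloxy)phenyl]ethanone; 5 tert-butyl 2-methylbut-3-en-2-yl carbonate
Product: 8 1-[4-methoxy-2-(2-methylbut-3-en-2-yloxy)-6-(triisopropylsilyloxy)phenyl]ethanone
Conditions: Pd(PPh3)4 (3 mol %), THF, 0 °C → rt
Reagents that add atoms: none
Why: Tsuji–Trost O-allylation: zerovalent palladium ionises 5 with loss of CO2, the released tert-butoxide deprotonates the phenol, and the phenoxide attacks the 1,1-dimethyl-π-allyl palladium complex at its more substituted terminus under kinetic control to give the tertiary aryl ether.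

Step 6
Reactants: 8 1-[4-methoxy-2-(2-methylbut-3-en-2-yloxy)-6-(triisopropylsilyloxy)phenyl]ethanone
Product: 10 1-[2-hydroxy-4-methoxy-3-(3-methylbut-2-enyl)-6-(triisopropylsilyloxy)phenyl]ethanone, via ortho-dienone 9 (not isolated)
Conditions: xylenes, 130 °C
Reagents that add atoms: none
Why: Aromatic Claisen rearrangement ([3,3]-sigmatropic, chair transition state) delivers the allyl terminus to the only free ortho carbon to give dienone 9, which enolises to the phenol; the allyl inversion turns the 1,1-dimethylallyl group into the prenyl group, and the new hydroxyl is held by the acetyl carbonyl, which guards against cyclisation onto the alkene.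

Step 7
Reactants: 10 1-[2-hydroxy-4-methoxy-3-(3-methylbut-2-enyl)-6-(triisopropylsilyloxy)phenyl]ethanone; 3 [3,4-bis(tert-butyldimethylsilyloxy)phenyl]methanol
Product: 11 1-[2-[[3,4-bis(tert-butyldimethylsilyloxy)phenyl]methoxy]-4-methoxy-3-(3-methylbut-2-enyl)-6-(triisopropylsilyloxy)phenyl]ethanone
Conditions: PPh3, DIAD, THF, 0 °C → rt
Reagents that add atoms: none
Why: Mitsunobu etherification: the primary benzylic alcohol is activated as its alkoxyphosphonium ion and displaced by the acidic, hydrogen-bonded phenol under neutral conditions that spare all three aryl silyl ethers.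

Step 8
Reactants: 11 1-[2-[[3,4-bis(tert-butyldimethylsilyloxy)phenyl]methoxy]-4-methoxy-3-(3-methylbut-2-enyl)-6-(triisopropylsilyloxy)phenyl]ethanone
Product: 13 2-diazo-1-[2-[[3,4-bis(tert-butyldimethylsilyloxy)phenyl]methoxy]-4-methoxy-3-(3-methylbut-2-enyl)-6-(triisopropylsilyloxy)phenyl]ethanone, via trifluoroacetyl diketone 12 (not isolated)
Conditions: LiN(SiMe3)2, THF, –78 °C; CF3CO2CH2CF3, –78 °C; aq. NH4Cl; then p-ABSA, Et3N, H2O (1 equiv), MeCN, rt
Reagents that add atoms: 4-acetamidobenzenesulfonyl azide (p-ABSA), CC(=O)Nc1ccc(cc1)S(=O)(=O)N=[N+]=[N-] (supplies the two diazo nitrogens); 2,2,2-trifluoroethyl trifluoroacetate, O=C(OCC(F)(F)F)C(F)(F)F (supplies the trifluoroacetyl group of 12 only)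
Why: Detrifluoroacetylative diazo transfer: Claisen condensation of the kinetic lithium enolate with the trifluoroacetate gives diketone 12, whose enolate adds to the sulfonyl azide and fragments, passing the trifluoroacetyl group to the sulfonamide nitrogen and leaving the diazomethyl ketone; the bulky triisopropylsilyl group should resist transfer from O5 to the enolate oxygen.

Step 9
Reactants: 13 2-diazo-1-[2-[[3,4-bis(tert-butyldimethylsilyloxy)phenyl]methoxy]-4-methoxy-3-(3-methylbut-2-enyl)-6-(triisopropylsilyloxy)phenyl]ethanone
Product: 14 (2S)-2-[3,4-bis(tert-butyldimethylsilyloxy)phenyl]-7-methoxy-8-(3-methylbut-2-enyl)-5-(triisopropylsilyloxy)-2,3-dihydrochromen-4-one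
Conditions: Rh2(PTTL)4 (dirhodium tetrakis[N-phthaloyl-tert-leucinate], 2 mol %, enantiomer chosen for (2S)-14), CH2Cl2, 4 Å MS, 0 °C, slow addition of 13
Reagents that add atoms: none
Why: Rh2(PTTL)4, a paddlewheel dimer of divalent rhodium, is attacked at an axial site by the diazo carbon of 13 and loses N2 to give an electrophilic rhodium carbene at C3. The carbene inserts into a C–H bond of the O1–CH2 group through a three-centre, hydride-transfer-like transition state in which C2–C3 bond formation and hydrogen migration to C3 are concerted, and the catalyst is released. The closest known reaction type is the chiral dirhodium carboxylate-catalysed intramolecular C–H insertion of ortho-alkoxyaryl α-diazoketones, which gives chroman-4-ones. Ring C closes by a 1,6-insertion (six-membered transition state through C3, C4, C4a, C8a, O1 and C2); the usual five-membered closure is unavailable because the fifth atom is O1, which bears no hydrogen. C2 is set by the catalyst: the four N-phthaloyl tert-leucinate ligands wall in the carbene so that one of the two enantiotopic benzylic hydrogens is presented preferentially, and since insertion goes with retention, replacement of the pro-S hydrogen gives 2S. The step needs chemoselectivity for C–H insertion over oxonium ylide formation at O1 followed by a [1,2]-benzyl shift; this is secured by the low basicity and crowding of the aryl ether oxygen between the acyl and prenyl groups, by the double activation of the C–H bond (α-oxygen and para-silyloxyaryl), and by the choice of a rhodium carboxylate over a copper catalyst. O5 is shut off by the triisopropylsilyl group, which has no C–H bond closer than a seven-membered transition state, and the prenyl group sits meta to the acyl carbon and cannot reach the carbene. Slow addition keeps the diazoketone concentration low and should suppress carbene dimerisation and intermolecular cyclopropanation of the prenyl alkene.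

Step 10
Reactants: 14 (2S)-2-[3,4-bis(tert-butyldimethylsilyloxy)phenyl]-7-methoxy-8-(3-methylbut-2-enyl)-5-(triisopropylsilyloxy)-2,3-dihydrochromen-4-one
Product: 15 (2S)-2-(3,4-dihydroxyphenyl)-5-hydroxy-7-methoxy-8-(3-methylbut-2-enyl)-2,3-dihydrochromen-4-one
Conditions: Bu4NF, AcOH (1:1, 3.5 equiv each), THF, 0 °C → rt
Reagents that add atoms: none
Why: Fluoride cleaves the three aryl Si–O bonds through pentacoordinate silicon; acetic acid protonates each phenoxide as it forms, so ring C should not open by retro-oxa-Michael reaction and C2 should keep its configuration, while the prenyl alkene and the methyl ether are inert.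

## Compound list

1 | 3,4-dihydroxybenzaldehyde | O=Cc1ccc(O)c(O)c1 | starting material
2 | 3,4-bis(tert-butyldimethylsilyloxy)benzaldehyde | O=Cc1ccc(O[Si](C)(C)C(C)(C)C)c(O[Si](C)(C)C(C)(C)C)c1 | intermediate
3 | [3,4-bis(tert-butyldimethylsilyloxy)phenyl]methanol | OCc1ccc(O[Si](C)(C)C(C)(C)C)c(O[Si](C)(C)C(C)(C)C)c1 | intermediate
4 | 2-methylbut-3-en-2-ol | C=CC(C)(C)O | starting material
5 | tert-butyl 2-methylbut-3-en-2-yl carbonate | C=CC(C)(C)OC(=O)OC(C)(C)C | intermediate
6 | 2',6'-dihydroxy-4'-methoxyacetophenone | CC(=O)c1c(O)cc(OC)cc1O | starting material
7 | 1-[2-hydroxy-4-methoxy-6-(triisopropylsilyloxy)phenyl]ethanone | CC(=O)c1c(O)cc(OC)cc1O[Si](C(C)C)(C(C)C)C(C)C | intermediate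
8 | 1-[4-methoxy-2-(2-methylbut-3-en-2-yloxy)-6-(triisopropylsilyloxy)phenyl]ethanone | CC(=O)c1c(OC(C)(C)C=C)cc(OC)cc1O[Si](C(C)C)(C(C)C)C(C)C | intermediate
9 | 2-acetyl-5-methoxy-6-(3-methylbut-2-enyl)-3-(triisopropylsilyloxy)cyclohexa-2,4-dien-1-one (racemic at C6) | CC(=O)C1=C(O[Si](C(C)C)(C(C)C)C(C)C)C=C(OC)C(CC=C(C)C)C1=O | intermediate
10 | 1-[2-hydroxy-4-methoxy-3-(3-methylbut-2-enyl)-6-(triisopropylsilyloxy)phenyl]ethanone | CC(=O)c1c(O)c(CC=C(C)C)c(OC)cc1O[Si](C(C)C)(C(C)C)C(C)C | intermediate
11 | 1-[2-[[3,4-bis(tert-butyldimethylsilyloxy)phenyl]methoxy]-4-methoxy-3-(3-methylbut-2-enyl)-6-(triisopropylsilyloxy)phenyl]ethanone | CC(=O)c1c(OCc2ccc(O[Si](C)(C)C(C)(C)C)c(O[Si](C)(C)C(C)(C)C)c2)c(CC=C(C)C)c(OC)cc1O[Si](C(C)C)(C(C)C)C(C)C | intermediate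
12 | 1-[2-[[3,4-bis(tert-butyldimethylsilyloxy)phenyl]methoxy]-4-methoxy-3-(3-methylbut-2-enyl)-6-(triisopropylsilyloxy)phenyl]-4,4,4-trifluorobutane-1,3-dione | O=C(CC(=O)C(F)(F)F)c1c(OCc2ccc(O[Si](C)(C)C(C)(C)C)c(O[Si](C)(C)C(C)(C)C)c2)c(CC=C(C)C)c(OC)cc1O[Si](C(C)C)(C(C)C)C(C)C | intermediate
13 | 2-diazo-1-[2-[[3,4-bis(tert-butyldimethylsilyloxy)phenyl]methoxy]-4-methoxy-3-(3-methylbut-2-enyl)-6-(triisopropylsilyloxy)phenyl]ethanone | COc1cc(O[Si](C(C)C)(C(C)C)C(C)C)c(C(=O)C=[N+]=[N-])c(OCc2ccc(O[Si](C)(C)C(C)(C)C)c(O[Si](C)(C)C(C)(C)C)c2)c1CC=C(C)C | intermediate
14 | (2S)-2-[3,4-bis(tert-butyldimethylsilyloxy)phenyl]-7-methoxy-8-(3-methylbut-2-enyl)-5-(triisopropylsilyloxy)-2,3-dihydrochromen-4-one | COc1cc(O[Si](C(C)C)(C(C)C)C(C)C)c2c(c1CC=C(C)C)O[C@H](c1ccc(O[Si](C)(C)C(C)(C)C)c(O[Si](C)(C)C(C)(C)C)c1)CC2=O | intermediate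
15 | (2S)-2-(3,4-dihydroxyphenyl)-5-hydroxy-7-methoxy-8-(3-methylbut-2-enyl)-2,3-dihydrochromen-4-one | COc1cc(O)c2c(c1CC=C(C)C)O[C@H](c1ccc(O)c(O)c1)CC2=O | target

## Step count and risks

Total step count: 10. Longest linear sequence: 7 steps (steps 4 to 10, from 6).

Least certain steps:

Step 9 (key step). The most likely failure is loss of chemoselectivity: the carbene attacks the lone pair of O1, and the resulting five-membered oxonium ylide undergoes a [1,2]-benzyl shift. The second risk is weak discrimination of the two enantiotopic hydrogens, because an acceptor-only carbene reacts through an early transition state. The fallback sets the stereocentre by conjugate addition and sets out from 10, so that steps 7 and 8 are not needed.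
- Condensation of 10 with Me2NCH(OMe)2 (toluene, 90 °C) should give the enaminone (E)-3-(dimethylamino)-1-[2-hydroxy-4-methoxy-3-(3-methylbut-2-enyl)-6-(triisopropylsilyloxy)phenyl]prop-2-en-1-one F1.
- Acid (TsOH, toluene) should close F1 with loss of dimethylamine to the chromone 7-methoxy-8-(3-methylbut-2-enyl)-5-(triisopropylsilyloxy)chromen-4-one F2.
- Separately, commercial 4-bromocatechol (Oc1ccc(Br)cc1O) is silylated (TBSCl, imidazole, DMF) to 4-bromo-1,2-bis(tert-butyldimethylsilyloxy)benzene F3.
- Bromine–lithium exchange (n-BuLi, THF, –78 °C), B(OiPr)3 and mild hydrolysis convert F3 into [3,4-bis(tert-butyldimethylsilyloxy)phenyl]boronic acid F4.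
- The known palladium-catalysed enantioselective conjugate addition of arylboronic acids to chromones then joins the two. The conditions are Pd(OCOCF3)2, 4-tert-butyl-2-(pyridin-2-yl)-4,5-dihydrooxazole of the configuration that gives 2S, NH4PF6, H2O, ClCH2CH2Cl, 60 °C. This should add the aryl group of F4 to C2 of F2 and come back to the route at 14.

Step 8. The likely failures are incomplete C-acylation of the enolate of the doubly ortho-substituted ketone, and loss or migration of the O5 silyl group during the enolate stage or under the aqueous amine of the diazo transfer. The fallback sets out from 11 and avoids strong base. Me2NCH(OMe)2 (toluene, 100 °C) should give the enaminone (E)-1-[2-[[3,4-bis(tert-butyldimethylsilyloxy)phenyl]methoxy]-4-methoxy-3-(3-methylbut-2-enyl)-6-(triisopropylsilyloxy)phenyl]-3-(dimethylamino)prop-2-en-1-one F5. Its electron-rich C=C bond should add 4-methylbenzenesulfonyl azide (MeCN, rt), and the triazoline should fragment to the sulfonyl formamidine and the diazoketone. This comes back to the route at 13.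

Step 5. The likely failures are attack of the phenoxide at the unsubstituted allyl terminus, palladium-mediated equilibration of the tertiary ether to the linear prenyl ether, and slow reaction of the hydrogen-bonded phenol. The fallback sets out from 7 and builds the tertiary ether through an alkyne. Copper-catalysed propargylation with 3-chloro-3-methylbut-1-yne (CC(C)(Cl)C#C), DBU and catalytic CuCl2·2H2O in MeCN at 0 °C should give 1-[4-methoxy-2-(2-methylbut-3-yn-2-yloxy)-6-(triisopropylsilyloxy)phenyl]ethanone F6. Semihydrogenation (H2, Pd/CaCO3 poisoned with Pb(OAc)2, quinoline, EtOAc) should then come back to the route at 8.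

Step 7. The likely failure is slow reaction of the doubly ortho-substituted, hydrogen-bonded phenol, so that the activated alcohol is consumed by alkylation of the reduced azodicarboxylate. The fallback sets out from 3 and uses a Williamson ether synthesis. An Appel reaction (CBr4, PPh3, CH2Cl2, 0 °C) should give 4-(bromomethyl)-1,2-bis(tert-butyldimethylsilyloxy)benzene F7, to be used at once. Alkylation of 10 with F7 (K2CO3, acetone, 40 °C) should come back to the route at 11. The triisopropylsilyl ether at O5 is the reason this base can be considered.

## Further compounds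

F1 | step 9 | (E)-3-(dimethylamino)-1-[2-hydroxy-4-methoxy-3-(3-methylbut-2-enyl)-6-(triisopropylsilyloxy)phenyl]prop-2-en-1-one | CN(C)/C=C/C(=O)c1c(O)c(CC=C(C)C)c(OC)cc1O[Si](C(C)C)(C(C)C)C(C)C
F2 | step 9 | 7-methoxy-8-(3-methylbut-2-enyl)-5-(triisopropylsilyloxy)chromen-4-one | O=c1ccoc2c(CC=C(C)C)c(OC)cc(O[Si](C(C)C)(C(C)C)C(C)C)c12
F3 | step 9 | 4-bromo-1,2-bis(tert-butyldimethylsilyloxy)benzene | Brc1ccc(O[Si](C)(C)C(C)(C)C)c(O[Si](C)(C)C(C)(C)C)c1
F4 | step 9 | [3,4-bis(tert-butyldimethylsilyloxy)phenyl]boronic acid | OB(O)c1ccc(O[Si](C)(C)C(C)(C)C)c(O[Si](C)(C)C(C)(C)C)c1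
F5 | step 8 | (E)-1-[2-[[3,4-bis(tert-butyldimethylsilyloxy)phenyl]methoxy]-4-methoxy-3-(3-methylbut-2-enyl)-6-(triisopropylsilyloxy)phenyl]-3-(dimethylamino)prop-2-en-1-one | CN(C)/C=C/C(=O)c1c(OCc2ccc(O[Si](C)(C)C(C)(C)C)c(O[Si](C)(C)C(C)(C)C)c2)c(CC=C(C)C)c(OC)cc1O[Si](C(C)C)(C(C)C)C(C)C
F6 | step 5 | 1-[4-methoxy-2-(2-methylbut-3-yn-2-yloxy)-6-(triisopropylsilyloxy)phenyl]ethanone | CC(=O)c1c(OC(C)(C)C#C)cc(OC)cc1O[Si](C(C)C)(C(C)C)C(C)C
F7 | step 7 | 4-(bromomethyl)-1,2-bis(tert-butyldimethylsilyloxy)benzene | BrCc1ccc(O[Si](C)(C)C(C)(C)C)c(O[Si](C)(C)C(C)(C)C)c1
A1 | alternative 1 | (5S)-5-[3,4-bis(methoxymethoxy)phenyl]-1-ethoxy-5-(5-methylhex-4-en-1-ynyloxy)pent-1-yn-3-one | CCOC#CC(=O)C[C@H](OC#CCC=C(C)C)c1ccc(OCOC)c(OCOC)c1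
A2 | alternative 1 | methoxyacetylene (methoxyethyne) | COC#C
A3 | alternative 1 | (2S)-2-[3,4-bis(methoxymethoxy)phenyl]-5-ethoxy-7-methoxy-8-(3-methylbut-2-enyl)-2,3-dihydrochromen-4-one | COc1cc(OCC)c2c(c1CC=C(C)C)O[C@H](c1ccc(OCOC)c(OCOC)c1)CC2=O
A4 | alternative 2 | 2-[(3S)-3-[3,4-bis(methoxymethoxy)phenyl]-1-(tert-butyldimethylsilyloxy)-3-hydroxypropyl]-5-methoxy-3-(methoxymethoxy)-6-(3-methylbut-2-enyl)phenyl trifluoromethanesulfonate | COc1cc(OCOC)c(C(O[Si](C)(C)C(C)(C)C)C[C@H](O)c2ccc(OCOC)c(OCOC)c2)c(OS(=O)(=O)C(F)(F)F)c1CC=C(C)C
A5 | alternative 2 | (2S)-2-[3,4-bis(methoxymethoxy)phenyl]-4-(tert-butyldimethylsilyloxy)-7-methoxy-5-(methoxymethoxy)-8-(3-methylbut-2-enyl)chroman | COc1cc(OCOC)c2c(c1CC=C(C)C)O[C@H](c1ccc(OCOC)c(OCOC)c1)CC2O[Si](C)(C)C(C)(C)C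
A6 | alternative 3 | 2-[1-[3,4-bis(methoxymethoxy)phenyl]ethenyloxy]-6-hydroxy-4-methoxy-3-(3-methylbut-2-enyl)benzaldehyde | COc1cc(O)c(C=O)c(OC(=C)c2ccc(OCOC)c(OCOC)c2)c1CC=C(C)C
A7 | alternative 3 | (2S)-2-[3,4-bis(methoxymethoxy)phenyl]-5-hydroxy-7-methoxy-8-(3-methylbut-2-enyl)-2,3-dihydrochromen-4-one | COc1cc(O)c2c(c1CC=C(C)C)O[C@H](c1ccc(OCOC)c(OCOC)c1)CC2=O
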